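**Retrosynthetic overview**
1. Target 16 ⇐ benzyl ether 15 (hydrogenolysis last) ⇐ epoxy alcohol 11 + benzylic Grignard reagent 14: the C1–C2 bond comes from opening the C2–C3 oxirane at C2.
2. 11 ⇐ cyclic iodocarbonate 9 ⇐ tert-butyl carbonate 7: the C3–O bond and the C3 stereocenter come from iodine-triggered delivery of the C5 carbonate oxygen to the C2=C3 alkene.
3. 7 ⇐ (R)-tridec-1-en-4-ol 5 ⇐ decanal 1 + allylmagnesium bromide 2: the C5 stereocenter comes from asymmetric allylboration.
4. Feature used: the open-chain 1,3-syn diol at C3/C5, whose C3–O bond lies next to C2, two carbons from the guaiacol ring (the only ring of the target). The C5 oxygen can reach C3 through a six-membered carbonate and leave C2 electrophilic for the benzylic carbon C1.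
5. Ring order: the arene is bought in; the 1,3-dioxan-2-one closes in step 3, is exchanged for the oxirane in step 4, and the oxirane is opened in step 6, so no ring made in the route remains.

Key step: step 3

Remark: chain atoms are numbered as in the target (C1 benzylic, C3 and C5 carbinol carbons, C6–C14 the nonyl tail); [4-(benzyloxy)-3-methoxyphenyl]methanol 12 is assumed to be purchasable (otherwise two routine steps from vanillin: O-benzylation, then NaBH4 reduction).

**Step 1**
Reactants: 1 decanal; 2 allylmagnesium bromide
Product: 5 (R)-tridec-1-en-4-ol, via allyldiisopinocampheylborane 3 (not isolated), via diisopinocampheylborinate 4 (not isolated)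
Conditions: (−)-Ipc2BOMe [from (+)-α-pinene], Et2O, −78 °C to rt; then 1, −78 °C; 3 M NaOH, 30% H2O2, rt
Reagents that add atoms: none
Why: Brown asymmetric allylboration, in which allylborane 3 transfers its allyl group through a closed chair six-membered transition state whose isopinocampheyl groups direct attack to the Si face of the unbranched aldehyde, so that borinate 4 and, after oxidative cleavage, alcohol 5 should carry the R configuration at the future C5.

**Step 2**
Reactants: 5 (R)-tridec-1-en-4-ol; 6 di-tert-butyl dicarbonate
Product: 7 tert-butyl (R)-tridec-1-en-4-yl carbonate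
Conditions: 4-(dimethylamino)pyridine (0.3 equiv), MeCN, rt
Reagents that add atoms: none
Why: Nucleophile-catalysed O-acylation (tert-butoxycarbonylation) of a secondary alcohol, which forms the mixed carbonate without touching the C–O bond of the stereocenter.

**Step 3**
Reactants: 7 tert-butyl (R)-tridec-1-en-4-yl carbonate
Product: 9 (4R,6R)-4-(iodomethyl)-6-nonyl-1,3-dioxan-2-one, via dioxocarbenium bromide 8 (not isolated)
Conditions: IBr (1 M in CH2Cl2), PhMe, −85 °C; aq Na2S2O3/NaHCO3
Reagents that add atoms: iodine monobromide, IBr
Why: IBr forms an iodonium ion on the terminal C2=C3 alkene and the carbonyl oxygen of the carbonate, tethered through the C5 oxygen, opens it at the internal carbon C3, making the C3–O and C2–I bonds and giving dioxocarbenium bromide 8, which loses its tert-butyl group to bromide and leaves the neutral carbonate 9. The closest known reaction type is the iodocarbonate cyclisation of homoallylic tert-butyl carbonates, a halocyclisation related to iodolactonisation. The single ring closed, the 1,3-dioxan-2-one, forms in a 6-exo mode with respect to the alkene. The new stereocenter C3 is controlled by the C5 center through a chair-like transition state that places the nonyl group and the iodonium-bearing carbon both equatorial, which leads to the cis-4,6-disubstituted ring and hence the 1,3-syn oxygen pattern (the center is labelled R in 9 only because CH2I outranks the ring CH2; it is the S center of the target). The step needs 1,3-syn diastereoselectivity and oxygen attack at C3 and not C2: the first should be secured by kinetic control with the highly electrophilic IBr at −85 °C in toluene, the second by the Markovnikov polarisation of the iodonium ion combined with the preference for a six- over a seven-membered ring. Chemoselectivity is not in question because the substrate holds one alkene and no other site for the electrophile, the electron-rich arene being attached only later.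

**Step 4**
Reactants: 9 (4R,6R)-4-(iodomethyl)-6-nonyl-1,3-dioxan-2-one
Product: 11 (2R)-1-[(2R)-oxiran-2-yl]undecan-2-ol, via iodo diol 10 (not isolated)
Conditions: K2CO3 (3 equiv), MeOH, 0 °C to rt
Reagents that add atoms: none
Why: Methoxide transesterifies the cyclic carbonate to release iodohydrin 10, whose C3 alkoxide displaces the neighbouring primary iodide in an intramolecular Williamson closure (3-exo-tet), and since no C–O bond at C3 or C5 is broken both configurations are kept.

**Step 5**
Reactants: 12 [4-(benzyloxy)-3-methoxyphenyl]methanol
Product: 13 1-(benzyloxy)-4-(chloromethyl)-2-methoxybenzene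
Conditions: SOCl2, CH2Cl2, 0 °C to rt
Reagents that add atoms: thionyl chloride, O=S(Cl)Cl
Why: Chlorodehydroxylation of an electron-rich benzylic alcohol through its chlorosulfite, under which the aryl benzyl ether should be stable.

**Step 6**
Reactants: 13 1-(benzyloxy)-4-(chloromethyl)-2-methoxybenzene; 11 (2R)-1-[(2R)-oxiran-2-yl]undecan-2-ol
Product: 15 (3S,5R)-1-[4-(benzyloxy)-3-methoxyphenyl]tetradecane-3,5-diol, via benzylic Grignard reagent 14 (not isolated)
Conditions: Mg turnings, THF, 0 °C (slow addition of 13, dilute); then CuI (10 mol%), 11 (0.33 equiv), −30 to 0 °C; aq NH4Cl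
Reagents that add atoms: none
Why: Slow addition of the chloride to excess magnesium should give Grignard reagent 14 with little Wurtz coupling, and its copper-catalysed SN2 opening of the terminal epoxide at the unsubstituted carbon C2 (one equivalent of 14 being spent on the free hydroxyl) forms the C1–C2 bond without touching C3 or C5.

**Step 7**
Reactants: 15 (3S,5R)-1-[4-(benzyloxy)-3-methoxyphenyl]tetradecane-3,5-diol
Product: 16 (3S,5R)-1-(4-hydroxy-3-methoxyphenyl)tetradecane-3,5-diol
Conditions: H2 (1 atm), 10% Pd/C, EtOAc, rt
Reagents that add atoms: none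
Why: Heterogeneous palladium-catalysed hydrogenolysis cleaves the benzylic C–O bond of the aryl benzyl ether, while the secondary alcohols, the methyl ether and the arene are inert under one atmosphere of hydrogen at room temperature.

**Compound list**
1 | decanal | CCCCCCCCCC=O | starting material
2 | allylmagnesium bromide | C=CC[Mg]Br | starting material
3 | (−)-B-allyldiisopinocampheylborane, allylbis[(1R,2S,3R,5R)-2,6,6-trimethylbicyclo[3.1.1]heptan-3-yl]borane (the isopinocampheyl groups are those that give (1R,2R,3R,5S)-isopinocampheol on oxidation) | C=CCB([C@@H]1C[C@@H]2C[C@H]([C@H]1C)C2(C)C)[C@@H]1C[C@@H]2C[C@H]([C@H]1C)C2(C)C | intermediate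
4 | (4R)-tridec-1-en-4-yl bis[(1R,2S,3R,5R)-2,6,6-trimethylbicyclo[3.1.1]heptan-3-yl]borinate | CCCCCCCCC[C@@H](OB([C@@H]1C[C@@H]2C[C@H]([C@H]1C)C2(C)C)[C@@H]1C[C@@H]2C[C@H]([C@H]1C)C2(C)C)CC=C | intermediate
5 | (R)-tridec-1-en-4-ol | CCCCCCCCC[C@@H](O)CC=C | intermediate
6 | di-tert-butyl dicarbonate | CC(C)(C)OC(=O)OC(=O)OC(C)(C)C | starting material
7 | tert-butyl (R)-tridec-1-en-4-yl carbonate | CCCCCCCCC[C@@H](OC(=O)OC(C)(C)C)CC=C | intermediate
8 | (4R,6R)-2-tert-butoxy-4-(iodomethyl)-6-nonyl-1,3-dioxan-2-ylium bromide (cis) | CCCCCCCCC[C@@H]1C[C@H](CI)O[C+](OC(C)(C)C)O1.[Br-] | intermediate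
9 | (4R,6R)-4-(iodomethyl)-6-nonyl-1,3-dioxan-2-one (cis) | CCCCCCCCC[C@@H]1C[C@H](CI)OC(=O)O1 | intermediate
10 | (2R,4R)-1-iodotridecane-2,4-diol | CCCCCCCCC[C@@H](O)C[C@@H](O)CI | intermediate
11 | (2R)-1-[(2R)-oxiran-2-yl]undecan-2-ol | CCCCCCCCC[C@@H](O)C[C@@H]1CO1 | intermediate
12 | [4-(benzyloxy)-3-methoxyphenyl]methanol | COc1cc(CO)ccc1OCc1ccccc1 | starting material
13 | 1-(benzyloxy)-4-(chloromethyl)-2-methoxybenzene | COc1cc(CCl)ccc1OCc1ccccc1 | intermediate
14 | [4-(benzyloxy)-3-methoxybenzyl]magnesium chloride | COc1cc(C[Mg]Cl)ccc1OCc1ccccc1 | intermediate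
15 | (3S,5R)-1-[4-(benzyloxy)-3-methoxyphenyl]tetradecane-3,5-diol | CCCCCCCCC[C@@H](O)C[C@@H](O)CCc1ccc(OCc2ccccc2)c(OC)c1 | intermediate
16 | (3S,5R)-1-(4-hydroxy-3-methoxyphenyl)tetradecane-3,5-diol | CCCCCCCCC[C@@H](O)C[C@@H](O)CCc1ccc(O)c(OC)c1 | target

**Step count**
Total steps: 7. Longest linear sequence: 6 (steps 1, 2, 3, 4, 6, 7).

**Steps most likely to fail**

Step 6. The electron-rich benzylic chloride may homocouple (Wurtz) while the Grignard reagent forms. The benzylic nucleophile may also react through its ring ortho position, and magnesium chloride may open the epoxide to a chlorohydrin while the alkoxide of the free hydroxyl slows the copper-catalysed path. The fallback replaces the benzylic organometallic by an acyl-anion equivalent and sets out from 11. 2-[4-(Benzyloxy)-3-methoxyphenyl]-1,3-dithiane F1 is made from purchasable 4-(benzyloxy)-3-methoxybenzaldehyde and propane-1,3-dithiol with BF3·OEt2. It is deprotonated with n-BuLi in THF at −30 °C and used in excess, one equivalent being spent on the hydroxyl of 11. Opening of the epoxide at C2 should give (2R,4R)-1-{2-[4-(benzyloxy)-3-methoxyphenyl]-1,3-dithian-2-yl}tridecane-2,4-diol F2. Raney Ni in ethanol then removes the dithiane and the sequence comes back to the route at 15; any loss of the benzyl ether under these conditions would only move material on to 16.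

Step 3. The 1,3-syn selectivity may erode if the cyclisation equilibrates or passes through a poorly ordered transition state. IBr may also simply add across the alkene without capture by the carbonate, or the tert-butyl carbonate may be lost to acid before it cyclises. The fallback replaces substrate-controlled oxygen delivery by catalyst-controlled resolution of an epoxide and sets out from 5. TBSCl and imidazole in DMF give tert-butyldimethyl{[(4R)-tridec-1-en-4-yl]oxy}silane F3. meta-Chloroperoxybenzoic acid in CH2Cl2 gives tert-butyldimethyl{[(2R)-1-(oxiran-2-yl)undecan-2-yl]oxy}silane F4 as both epimers at the oxirane carbon. Hydrolytic kinetic resolution follows, with about 0.55 equiv of water and [N,N'-bis(3,5-di-tert-butylsalicylidene)-1,2-cyclohexanediaminato]cobalt acetate (trivalent cobalt), using the catalyst enantiomer that hydrolyses the (S)-oxirane. This should leave tert-butyldimethyl{[(2R)-1-[(2R)-oxiran-2-yl]undecan-2-yl]oxy}silane F5, separable from the diol of the other epimer. Tetrabutylammonium fluoride buffered with AcOH in THF removes the silyl group and comes back to the route at 11.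

Step 1. The enantioselectivity of allyl transfer to an unbranched aldehyde may fall short of what a single-enantiomer target needs, since magnesium salts and temperatures above −78 °C erode it. The minor enantiomer cannot be removed later, because C3 is set relative to C5. The fallback replaces asymmetric allyl addition by epoxide resolution and vinyl addition, and sets out from 1. Corey–Chaykovsky methylenation (trimethylsulfonium iodide, NaH, DMSO/THF) gives racemic 2-nonyloxirane F6. Hydrolytic kinetic resolution with the same cobalt acetate catalyst, in the enantiomer that consumes the (S)-epoxide, should leave (2R)-2-nonyloxirane F7 in high enantiomeric purity. Vinylmagnesium bromide with catalytic CuI in THF at −30 °C opens it at the terminal carbon and comes back to the route at 5.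

**Further compounds**
F1 | step 6 | 2-[4-(benzyloxy)-3-methoxyphenyl]-1,3-dithiane | COc1cc(C2SCCCS2)ccc1OCc1ccccc1
F2 | step 6 | (2R,4R)-1-{2-[4-(benzyloxy)-3-methoxyphenyl]-1,3-dithian-2-yl}tridecane-2,4-diol | CCCCCCCCC[C@@H](O)C[C@@H](O)CC1(SCCCS1)c1ccc(OCc2ccccc2)c(OC)c1
F3 | step 3 | tert-butyldimethyl{[(4R)-tridec-1-en-4-yl]oxy}silane | CCCCCCCCC[C@@H](O[Si](C)(C)C(C)(C)C)CC=C
F4 | step 3 | tert-butyldimethyl{[(2R)-1-(oxiran-2-yl)undecan-2-yl]oxy}silane, both oxirane epimers | CCCCCCCCC[C@@H](O[Si](C)(C)C(C)(C)C)CC1CO1
F5 | step 3 | tert-butyldimethyl{[(2R)-1-[(2R)-oxiran-2-yl]undecan-2-yl]oxy}silane | CCCCCCCCC[C@@H](O[Si](C)(C)C(C)(C)C)C[C@@H]1CO1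
F6 | step 1 | 2-nonyloxirane, racemic | CCCCCCCCCC1CO1
F7 | step 1 | (2R)-2-nonyloxirane | CCCCCCCCC[C@@H]1CO1
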